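The decision is which temperature programme to run, and the choice rests on how much target survives next to its isomer and the side product.

| setting | larch | oak | ash |
|---|---|---|---|
| substrate | 0.050 M | 0.050 M | 0.050 M |
| coupling partner | 0.250 M | 0.250 M | 0.250 M |
| rival reagent | 0.0900 M | 0.0900 M | 0.0900 M |
| time | 10 h | 10 h | 10 h |
| remark | at 20 °C until 8.0 h, from then on at 5 °C |  |  |
| temperature |  | 20 °C | 5 °C |

    rival reagent → decomposed reagent (k1 = 0.0011 min⁻¹, Ea1 = 97.0 kJ mol⁻¹)
    substrate + rival reagent → side product (k2 = 0.022 M⁻¹ min⁻¹, Ea2 = 76.0 kJ mol⁻¹)
    target ⇌ isomer of the product (K3 = 1.1, k3 = 0.0025 min⁻¹, Ea3 = 98.0 kJ mol⁻¹, ΔH3 = −25.0 kJ mol⁻¹)
    crystals ⇌ target, rate k4*(cs4 - [target]) while solid is left; crystals form when [target] > cs4 (cs4 = 33 mM, k4 = 0.20 min⁻¹)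
    substrate + coupling partner → target (k5 = 0.017 M⁻¹ min⁻¹, Ea5 = 71.0 kJ mol⁻¹)
    (constants at 20 °C)

1. the best flask by share of target in all that became target or side product or isomer of the product; "all alike" if 1.5 percentage points covers them all (larch / oak / ash / all alike)
2. share of target in all that became target or side product or isomer of the product, larch
3. share of target in all that became target or side product or isomer of the product, oak
4. share of target in all that became target or side product or isomer of the product, ash

- target is meant together with its crystals
- solid, in amounts per volume of the solution: crystals
- the list of constants is for 20 °C, to be carried to other temperatures by the activation energies and enthalpies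

Two of us argue at the board, and both set crystals aside, which is an assumption, since the charge of substrate, 0.050 M, stands above the solubility, 33 mM.

The first sees a fork. Substrate goes towards target at its constant times c(coupling partner), and to side product at its constant times c(rival reagent). The ratio of these is a selectivity factor, and taken at the start, with the constants carried to each temperature by their activation energies, it gives a branch share of 68.2% in oak and 70.6% in ash. Larch starts as oak does, so the flasks lie 2.4 percentage points apart, with the margin at 1.5 points.

The second, who is me, answers that the branch share counts target and isomer together, and the question doesn't. Target relaxes towards its isomer with a rate constant λ, the forward and back constants added. In ash the enthalpy of step 3 carries the equilibrium constant to 1.91. That gives a relaxation half-life of 2.42 h at 20 °C and 26.5 h in ash, so the run of 10 h is longer than the first and shorter than the second.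

Integrate that rate for target made at a steady pace over a time t. The part turned to isomer is K/(one plus K) times one minus (one minus e to the minus λt)/λt, with K the equilibrium constant. The remainder is 92.1% in ash and 64.9% in oak. For larch I count the warm 8.0 h and treat the chill as a stop, which gives 68.2%.

This kept fraction, times the branch share, is my estimate of the share: 46.5% for larch, 44.3% for oak, 65.0% for ash, and best ash. In oak substrate has, at the starting concentrations, a half-life near 1.85 h, shorter than the run, so making is not steady there and I expect my warm figures to come out high.

The forecast stands on my side with 43% for larch, 42% for oak and 65% for ash, and names ash as best, saying of the isomerisation that “its high activation energy hits it hardest”. My oak figure lies above its number.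

The simulation gives 42.7% for larch, 40.4% for oak and 65.1% for ash, so ash is best, and crystals stood at 0% in ash.

The fork has its region early, well inside the relaxation half-life: ash at 5.00 h holds 0.950% of isomer against 20.7% of target. At 10.0 h, ash holds 91.1% of target among target and isomer, against the kept 92.1%. The neighbour is ash with 0.036 M of rival reagent, at the same temperature and time, so I carry the kept fraction over. Its branch share becomes 85.7%, and the product is 78.9%; that flask gave 78.7%.

All constants come from no measurement; the run is a simulation.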